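A small charge of partner, dosed into substrate, can be read by what is missing: the partner fed so far minus the target found is the part not yet target, and at the end of Sunday's dose of 0.50 equiv at 15 °C that part reads 14.0 % of the partner fed.

| flask | substrate | partner | temperature | remark | time |
|---|---|---|---|---|---|
| Sunday's | 1 M | 0.50 equiv (fed, over 8.0 min) | 15 °C | run made earlier; the fed solution adds 0.10 times the starting volume |  |
| Tuesday's | 1 M | 0.75 equiv (fed, over 8.0 min) | 48 °C | run made earlier; the fed solution adds 0.10 times the starting volume |  |
| elm | 1.0 M | 1.00 equiv (fed, over 8.0 min) | 30 °C | the fed solution adds 0.10 times the starting volume | 8.0 min |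
| cedar | 1.0 M | 1.00 equiv (fed, over 8.0 min) | 0 °C | the fed solution adds 0.10 times the starting volume | 8.0 min |
| larch | 1.0 M | 1.00 equiv (fed, over 8.0 min) | 60 °C | the fed solution adds 0.10 times the starting volume | 8.0 min |

| run | time / min | target / % |
|---|---|---|
| Sunday's | 4.00 | 20 |
| Sunday's | 8.00 | 43 |
| Sunday's | 12.0 | 49 |
| Sunday's | 15.0 | 48 |
| Sunday's | 20.0 | 50 |
| Tuesday's | 0.333 | 4 |
| Tuesday's | 0.500 | 6 |
| Tuesday's | 1.00 | 12 |
| Tuesday's | 2.00 | 23 |
| Tuesday's | 4.00 | 39 |

(scatter of a reading: 2 percentage points)

1. the flask that comes out highest in amount of target, in percent of the substrate charged, or "all alike" when all lie within 1.5 percentage points (elm / cedar / larch / all alike)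
2. target at the end, in percent of the substrate charged, elm
3. target at the end, in percent of the substrate charged, cedar
4. target at the end, in percent of the substrate charged, larch

- charges are per starting volume, the dose included; the dosed solution carries all of it
- the numbers in the tables scatter by 2 percentage points (one standard deviation)
- a reading or a percentage of target counts all its forms, free or not

In Sunday's first minutes the drops meet substrate in excess, and the target curve follows the feed at a distance: 20 % stands at 4.00 min against 25.0 % fed. A distance held under a steady feed is a time, so the fraction left at the end of a dose lasting t_f is τ/t_f, and Sunday's end reading gives τ = 1.12 min, the lag time, the time by which target trails the feed, give or take 0.320 min from the scatter. After the dose Sunday's shortfall closes within the scatter, with target reading 50 % at 20.0 min, the amount fed, and partner is the limiting reagent there. The new flasks get no such tail, since they stop at 8.0 min, as the dose ends, so their fraction left is reckoned here as τ/t_f.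

Tuesday's flask at 48 °C shows no shortfall beyond the scatter, with 39 % at 4.00 min against 37.5 % fed, so a gap of one standard deviation there stands for a τ of about 0.213 min, and this estimate puts the ratio of τ between the two runs, which differ in charge as well as in temperature, at about 5.26 or more. Carrying that ratio at an even pace per degree, the reckoning here leaves 29.7 % in cedar, 6.59 % in elm and 1.46 % in larch. Target would then be 70.3 %, 93.4 % and 98.5 %. These figures are estimates with a further reservation: the new flasks get 1.00 equiv against Sunday's 0.50 equiv, and τ may lengthen as substrate thins.

The forecast names larch and gives 85 % for elm, 58 % for cedar and 92 % for larch, each lower than the figures reckoned here, and it holds that “Near equivalence the reaction starves”.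

The flasks end at 87.8 % in elm, 37.7 % in cedar and 94.6 % in larch, which is highest.

    open intermediate + second intermediate → target (k = 0.0308 M⁻¹ s⁻¹, Ea = 42.0 kJ mol⁻¹)
    partner → second intermediate (k = 0.0349 s⁻¹, Ea = 74.0 kJ mol⁻¹)
    substrate ⇌ open intermediate (K = 0.633, k = 0.00154 s⁻¹, Ea = 78.0 kJ mol⁻¹, ΔH = 28.0 kJ mol⁻¹)
    crystals ⇌ target, rate k4*(cs4 - [target]) while solid is left; crystals form when [target] > cs4 (solubility = 0.520 M, k = 0.134 s⁻¹)
    2 second intermediate → homo product (k = 0.00100 M⁻¹ s⁻¹, Ea = 63.0 kJ mol⁻¹)
    (constants at 0 °C)

Cedar lies 20 percentage points below the forecast, and at 8.00 min it still holds substrate 55.8 %, partner 5.97 % of its own charge and second intermediate 0.437 M. Its fraction not yet target, 62.3 %, is a τ of 4.99 min, longer than Sunday's reading by a ratio of 4.46. In larch the same subtraction leaves 5.40 %, a τ of 0.429 min.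

Readings and results stem from a simulated flask for an exercise.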